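## Retrosynthetic overview

1. Ring numbering: O1–O2–C3(H, CH2CO2Me)–C4=C5–C6(OMe, C18 chain). Xestin B 22 is the (6S) member of the C6-epimer pair 21, which is cut at the ring alkene C4=C5 to give the acyclic bis-allylic peroxyketal 20 (ring-closing metathesis, step 14); the 1,2-dioxine is the only ring and is closed last.
2. Enabling feature: the O1–O2 bridge makes both C3 and C6 allylic, so cutting C4=C5 leaves two vinyl groups joined by the four-atom C3–O2–O1–C6 tether. Re-closure can only give the six-membered ring with the cis alkene, and C6 sits at the ketal oxidation level of a vinyl ketone.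
3. 20 is cut at C6–O1 (the fully substituted carbon) into hydroperoxide 19 and 1-alkyl-1-methoxyallene 10; protonation of the allene unveils the C6 vinyl group and the ketal carbon at once.
4. 19 comes from an amine-catalysed asymmetric peroxidation of penta-2,4-dienal 13 with hydroperoxide 15 (sets C3); 10 comes from lithiated methoxyallene and iodide 7, itself made from sorbyl acetate and a C12 Grignard reagent.
5. C6 is formed without control in step 13, so 20 and 21 are carried as epimer pairs; step 15 takes out the (6S) epimer and returns the (6R) epimer to the pair by acid-catalysed methoxy exchange.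

Key step: step 14

Assumption: the sense of induction in step 9 follows the usual shielding model for diarylprolinol silyl ether iminium ions, which assigns the (R)-catalyst to the (3R) product; if the sense proved opposite, the enantiomeric catalyst would be used.

## Route

Step 1
Reactants: 1 12-bromododecan-1-ol
Product: 2 (12-bromododecyloxy)(tert-butyl)dimethylsilane
Conditions: TBSCl, imidazole, CH2Cl2, 0 °C → rt
Reagents that add atoms: tert-butyldimethylsilyl chloride, CC(C)(C)[Si](C)(C)Cl
Why: Standard silylation of a primary alcohol, which masks the hydroxyl group for the Grignard formation that follows.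

Step 2
Reactants: 2 (12-bromododecyloxy)(tert-butyl)dimethylsilane; 3 (2E,4E)-hexa-2,4-dien-1-yl acetate (sorbyl acetate)
Product: 5 tert-butyldimethyl{[(14E,16E)-octadeca-14,16-dien-1-yl]oxy}silane, via Grignard reagent 4 (not isolated)
Conditions: Mg, THF, 40 °C; then 3, Li2CuCl4 (3 mol%), THF, −20 → 0 °C
Reagents that add atoms: none
Why: Kochi-type copper-catalysed coupling of an alkyl Grignard reagent with an allylic acetate; substitution at the acetate-bearing carbon of the dienyl acetate should keep the E,E-diene, as in pheromone-type sorbyl couplings, and no stereocenter is formed.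

Step 3
Reactants: 5 tert-butyldimethyl{[(14E,16E)-octadeca-14,16-dien-1-yl]oxy}silane
Product: 6 (14E,16E)-octadeca-14,16-dien-1-ol
Conditions: CSA (10 mol%), MeOH/CH2Cl2, rt
Reagents that add atoms: none
Why: Acid-catalysed methanolysis of a primary TBS ether, mild enough to leave the conjugated diene untouched.

Step 4
Reactants: 6 (14E,16E)-octadeca-14,16-dien-1-ol
Product: 7 (2E,4E)-18-iodooctadeca-2,4-diene
Conditions: I2, PPh3, imidazole, CH2Cl2, 0 °C
Reagents that add atoms: iodine, II
Why: Appel-type iodination through the alkoxyphosphonium iodide, an SN2 displacement at a primary carbon far from the diene.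

Step 5
Reactants: 7 (2E,4E)-18-iodooctadeca-2,4-diene; 8 methoxyallene (1-methoxypropa-1,2-diene)
Product: 10 (17E,19E)-3-methoxyhenicosa-1,2,17,19-tetraene, via lithiated methoxyallene 9 (not isolated)
Conditions: 8, n-BuLi, THF, −40 °C; then 7, −78 °C → rt; filtration through basic alumina
Reagents that add atoms: none
Why: α-Lithiation of methoxyallene and SN2 alkylation with a primary iodide is standard alkoxyallene chemistry, and the diene is inert to the organolithium at low temperature.

Step 6
Reactants: 11 (2E)-penta-2,4-dienoic acid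
Product: 12 (2E)-penta-2,4-dien-1-ol
Conditions: LiAlH4, Et2O, 0 °C
Reagents that add atoms: none
Why: Hydride reduction of a carboxylic acid to the primary allylic alcohol, as practised for sorbic acid; the conjugated diene should survive at 0 °C.

Step 7
Reactants: 12 (2E)-penta-2,4-dien-1-ol
Product: 13 (2E)-penta-2,4-dienal
Conditions: MnO2 (activated, excess), CH2Cl2, rt; filtered, solvent exchanged for toluene, used as a solution
Reagents that add atoms: none
Why: Chemoselective MnO2 oxidation of an allylic alcohol to the enal without touching the diene geometry.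

Step 8
Reactants: 14 2,3-dimethylbut-2-ene
Product: 15 2-methoxyprop-2-yl hydroperoxide (2-hydroperoxy-2-methoxypropane)
Conditions: O3, MeOH/CH2Cl2, −78 °C
Reagents that add atoms: ozone, O=[O+][O-]; methanol, CO
Why: Ozonolysis in methanol, in which the Criegee carbonyl oxide is trapped by methanol to give the α-methoxy hydroperoxide and acetone.

Step 9
Reactants: 13 (2E)-penta-2,4-dienal; 15 2-methoxyprop-2-yl hydroperoxide
Product: 16 (3R)-3-[(2-methoxypropan-2-yl)peroxy]pent-4-enal
Conditions: (R)-2-{bis[3,5-bis(trifluoromethyl)phenyl](trimethylsilyloxy)methyl}pyrrolidine (10 mol%), 13 (2 equiv), toluene, 0 °C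
Reagents that add atoms: none
Why: Iminium-catalysed asymmetric peroxidation (oxa-Michael addition of a tertiary α-alkoxy hydroperoxide to an enal); the diarylsilyloxymethyl group shields one face of the E,s-trans iminium ion, so the O–C3 bond should form on the open face of the β-carbon to give 3R, and O-nucleophiles normally attack dienals at the β- rather than the δ-carbon.

Step 10
Reactants: 16 (3R)-3-[(2-methoxypropan-2-yl)peroxy]pent-4-enal
Product: 17 (3R)-3-[(2-methoxypropan-2-yl)peroxy]pent-4-enoic acid
Conditions: NaClO2, NaH2PO4, 2-methylbut-2-ene, t-BuOH/H2O, 0 °C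
Reagents that add atoms: sodium chlorite, [Na+].[O-]Cl=O
Why: Pinnick oxidation under a mildly acidic buffer, which avoids the base-induced β-elimination of the peroxide and should spare the vinyl group (scavenger) and the perketal.

Step 11
Reactants: 17 (3R)-3-[(2-methoxypropan-2-yl)peroxy]pent-4-enoic acid
Product: 18 methyl (3R)-3-[(2-methoxypropan-2-yl)peroxy]pent-4-enoate
Conditions: TMSCHN2, toluene/MeOH (4:1), 0 °C
Reagents that add atoms: (trimethylsilyl)diazomethane, C[Si](C)(C)C=[N+]=[N-]
Why: Neutral methylation of the carboxylic acid by diazomethane generated in the flask, so that no base meets the β-peroxy ester.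

Step 12
Reactants: 18 methyl (3R)-3-[(2-methoxypropan-2-yl)peroxy]pent-4-enoate
Product: 19 methyl (3R)-3-hydroperoxypent-4-enoate
Conditions: PPTS (10 mol%), MeOH, 0 °C → rt
Reagents that add atoms: none
Why: Acid-catalysed transketalisation to 2,2-dimethoxypropane, the standard release of a hydroperoxide from its 2-methoxyprop-2-yl perketal, which does not touch C3.

Step 13
Reactants: 19 methyl (3R)-3-hydroperoxypent-4-enoate; 10 (17E,19E)-3-methoxyhenicosa-1,2,17,19-tetraene
Product: 20 methyl (3R)-3-{[(17E,19E)-3-methoxyhenicosa-1,17,19-trien-3-yl]peroxy}pent-4-enoate (both epimers at the ketal carbon)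
Conditions: 10 (1.1 equiv), PPTS (5 mol%), CH2Cl2, −20 → 0 °C; then Et3N; chromatography on Et3N-deactivated silica
Reagents that add atoms: none
Why: Proposed new method: PPTS should protonate the central allene carbon of 10 to give the 1-alkyl-1-methoxyallyl (vinyl oxocarbenium) cation, which the hydroperoxide oxygen of 19 captures at the methoxy-bearing carbon to give the vinyl-substituted mixed peroxyketal; the closest known reactions are the acid-catalysed perketalisation of hydroperoxides with 2-methoxypropene and the acid-catalysed addition of alcohols to alkoxyallenes giving acrolein-type acetals; the new ketal carbon (future C6) is formed without control, both epimers being expected in comparable amounts, and C3 is untouched.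

Step 14
Reactants: 20 methyl (3R)-3-{[(17E,19E)-3-methoxyhenicosa-1,17,19-trien-3-yl]peroxy}pent-4-enoate (both ketal epimers)
Product: 21 methyl 2-[(3R)-6-methoxy-6-[(14E,16E)-octadeca-14,16-dien-1-yl]-3,6-dihydro-1,2-dioxin-3-yl]acetate (both C6 epimers, 6S and 6R)
Conditions: first-generation Grubbs catalyst RuCl2(PCy3)2(=CHPh) (5 mol%), CH2Cl2 (2 mM), 30 °C, argon sparge; then ethyl vinyl ether; filtration through Et3N-deactivated silica
Reagents that add atoms: none
Why: Ring-closing olefin metathesis by the Chauvin mechanism: the ruthenium benzylidene loads onto the unhindered vinyl group at C3, the new alkylidene undergoes [2+2] cycloaddition and cycloreversion with the vinyl group on the fully substituted ketal carbon C6, and ethene is lost as the C4=C5 bond forms. The closest known reaction types are the ring-closing metathesis of acrolein-derived mixed acetals (alkoxyallene adducts) to 2-alkoxy-3,6-dihydro-2H-pyrans and ruthenium-catalysed metathesis of alkenes that carry dialkyl peroxide and peroxyketal groups. The only ring, the six-membered 1,2-dioxine, is closed by metathesis across the C3–O2–O1–C6 tether, and the ring size allows only the cis C4=C5 alkene. No stereocenter is formed: C3 (R, from step 9) is untouched and each ketal epimer of 20 passes its configuration on to C6 of 21, so the epimer pair is carried to step 15, where C6 is fixed. The selectivity needed is reaction of the two terminal vinyl groups in preference to the remote E,E-diene and the O–O bond; it rests on the fast six-membered closure between monosubstituted alkenes, on the first-generation catalyst, which reacts only sluggishly with 1,2-disubstituted and conjugated alkenes, on high dilution with removal of ethene, and on quenching at full conversion.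

Step 15
Reactants: 21 methyl 2-[(3R)-6-methoxy-6-[(14E,16E)-octadeca-14,16-dien-1-yl]-3,6-dihydro-1,2-dioxin-3-yl]acetate (both C6 epimers)
Product: 22 xestin B, methyl 2-[(3R,6S)-6-methoxy-6-[(14E,16E)-octadeca-14,16-dien-1-yl]-3,6-dihydro-1,2-dioxin-3-yl]acetate
Conditions: chromatography on Et3N-deactivated silica to take out the (6S) epimer; the remaining (6R) epimer: CSA (5 mol%), MeOH, 0 °C → rt; NaHCO3; chromatography again, the cycle repeated
Reagents that add atoms: methanol, CO
Why: Acid-catalysed anomerisation of a cyclic methoxy peroxyketal: ionisation of the C6–OMe bond gives the ring peroxycarbenium ion and methanol re-adds from either face, so the (6R) epimer is converted into the pair again while the (6S) epimer (methoxy trans to the C3 side chain), a cyclic diastereomer that should be separable, is drawn off; C6 is fixed in this way by equilibration and separation, and C3 is not involved.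

## Compound list

1 | 12-bromododecan-1-ol | OCCCCCCCCCCCCBr | starting material
2 | (12-bromododecyloxy)(tert-butyl)dimethylsilane | CC(C)(C)[Si](C)(C)OCCCCCCCCCCCCBr | intermediate
3 | (2E,4E)-hexa-2,4-dien-1-yl acetate (sorbyl acetate) | C/C=C/C=C/COC(C)=O | starting material
4 | [12-(tert-butyldimethylsilyloxy)dodecyl]magnesium bromide | CC(C)(C)[Si](C)(C)OCCCCCCCCCCCC[Mg]Br | intermediate
5 | tert-butyldimethyl{[(14E,16E)-octadeca-14,16-dien-1-yl]oxy}silane | C/C=C/C=C/CCCCCCCCCCCCCO[Si](C)(C)C(C)(C)C | intermediate
6 | (14E,16E)-octadeca-14,16-dien-1-ol | C/C=C/C=C/CCCCCCCCCCCCCO | intermediate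
7 | (2E,4E)-18-iodooctadeca-2,4-diene | C/C=C/C=C/CCCCCCCCCCCCCI | intermediate
8 | methoxyallene (1-methoxypropa-1,2-diene) | COC=C=C | starting material
9 | 1-lithio-1-methoxypropa-1,2-diene | COC([Li])=C=C | intermediate
10 | (17E,19E)-3-methoxyhenicosa-1,2,17,19-tetraene | C/C=C/C=C/CCCCCCCCCCCCCC(OC)=C=C | intermediate
11 | (2E)-penta-2,4-dienoic acid | C=C/C=C/C(=O)O | starting material
12 | (2E)-penta-2,4-dien-1-ol | C=C/C=C/CO | intermediate
13 | (2E)-penta-2,4-dienal | C=C/C=C/C=O | intermediate
14 | 2,3-dimethylbut-2-ene | CC(C)=C(C)C | starting material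
15 | 2-methoxyprop-2-yl hydroperoxide | COC(C)(C)OO | intermediate
16 | (3R)-3-[(2-methoxypropan-2-yl)peroxy]pent-4-enal | C=C[C@@H](CC=O)OOC(C)(C)OC | intermediate
17 | (3R)-3-[(2-methoxypropan-2-yl)peroxy]pent-4-enoic acid | C=C[C@@H](CC(=O)O)OOC(C)(C)OC | intermediate
18 | methyl (3R)-3-[(2-methoxypropan-2-yl)peroxy]pent-4-enoate | C=C[C@@H](CC(=O)OC)OOC(C)(C)OC | intermediate
19 | methyl (3R)-3-hydroperoxypent-4-enoate | C=C[C@@H](CC(=O)OC)OO | intermediate
20 | methyl (3R)-3-{[(17E,19E)-3-methoxyhenicosa-1,17,19-trien-3-yl]peroxy}pent-4-enoate, both epimers at the ketal carbon | C/C=C/C=C/CCCCCCCCCCCCCC(OC)(C=C)OO[C@@H](C=C)CC(=O)OC | intermediate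
21 | methyl 2-[(3R)-6-methoxy-6-[(14E,16E)-octadeca-14,16-dien-1-yl]-3,6-dihydro-1,2-dioxin-3-yl]acetate, both C6 epimers (6S and 6R) | C/C=C/C=C/CCCCCCCCCCCCCC1(OC)C=C[C@@H](CC(=O)OC)OO1 | intermediate
22 | xestin B, methyl 2-[(3R,6S)-6-methoxy-6-[(14E,16E)-octadeca-14,16-dien-1-yl]-3,6-dihydro-1,2-dioxin-3-yl]acetate | C/C=C/C=C/CCCCCCCCCCCCC[C@@]1(OC)C=C[C@@H](CC(=O)OC)OO1 | target

## Step count and risks

Total step count: 15.

Longest linear sequence: 9 steps (11 → 12 → 13 → 16 → 17 → 18 → 19 → 20 → 21 → 22; steps 6, 7, 9, 10, 11, 12, 13, 14, 15). The chain branch (1 → 2 → 5 → 6 → 7 → 10 → 20 → 21 → 22) is 8 steps.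

Three steps most likely to fail:

1. Step 13 (proposed new method). The allyl cation may be captured at its terminal carbon (conjugate addition), a second exchange may lead on to the bis-peroxyketal, or the allene may be lost by hydration before the hydroperoxide adds. The fallback uses known chemistry, sets out from 10 and 19 and comes back at 20. Acid-catalysed addition of methanol to 10 (PPTS, MeOH, 0 °C; the known alcohol addition to alkoxyallenes) gives the dimethyl ketal (17E,19E)-3,3-dimethoxyhenicosa-1,17,19-triene F1. Acid-catalysed exchange of one methoxy group of F1 by hydroperoxide 19 (CSA cat., 5 Å molecular sieves, CH2Cl2, 0 °C; the known peroxyketal formation from ketals and hydroperoxides under reversible conditions) then gives 20.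

2. Step 14 (key step). The ruthenium alkylidene may be diverted to the remote diene (exchange or loss of its terminal propenyl unit), or closure at the hindered vinyl group may be slow enough for the O–O bond to destroy the catalyst. In the fallback the diene is built after ring closure; it sets out from 4, 9 and 19 and comes back at 21. Opening of oxirane by Grignard reagent 4 (copper iodide CuI, 5 mol%, THF, −30 °C) gives 14-{[tert-butyl(dimethyl)silyl]oxy}tetradecan-1-ol F2, and iodination as in step 4 gives tert-butyl[(14-iodotetradecyl)oxy]dimethylsilane F3. Alkylation of 9 with F3 as in step 5 gives tert-butyl[(15-methoxyheptadeca-15,16-dien-1-yl)oxy]dimethylsilane F4, and addition of 19 as in step 13 gives methyl (3R)-3-[(17-{[tert-butyl(dimethyl)silyl]oxy}-3-methoxyheptadec-1-en-3-yl)peroxy]pent-4-enoate F5. Ring-closing metathesis, now free of any competing diene so that the more active second-generation Hoveyda–Grubbs catalyst RuCl2(H2IMes)(=CH-C6H4-2-OiPr) can be used, gives methyl 2-[(3R)-6-(14-{[tert-butyl(dimethyl)silyl]oxy}tetradecyl)-6-methoxy-3,6-dihydro-1,2-dioxin-3-yl]acetate F6 (both C6 epimers). HF·pyridine (THF/pyridine, 0 °C) gives methyl 2-[(3R)-6-(14-hydroxytetradecyl)-6-methoxy-3,6-dihydro-1,2-dioxin-3-yl]acetate F7, and Dess–Martin periodinane with NaHCO3 gives methyl 2-[(3R)-6-methoxy-6-(14-oxotetradecyl)-3,6-dihydro-1,2-dioxin-3-yl]acetate F8. An E-selective Wittig reaction with the allylic ylide from tributyl[(2E)-but-2-en-1-yl]phosphonium bromide F9 (made from tributylphosphine and (E)-1-bromobut-2-ene; KOtBu, THF, ylide as limiting reagent, F8 added at −78 °C) gives the epimer pair 21, which goes on to step 15.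

3. Step 9. The hydroperoxide may add at the unsubstituted terminal carbon of the dienyl iminium ion (1,6-addition), the β-peroxy enamine may collapse to an epoxide, and the dienal may polymerise. The fallback uses a stable, δ-substituted dienal whose extra carbon leaves in the ring closure; it sets out from 15 and comes back at 21. The same amine-catalysed peroxidation of commercial (2E,4E)-hexa-2,4-dienal with 15 gives (3R,4E)-3-[(2-methoxypropan-2-yl)peroxy]hex-4-enal F10. Oxidation as in step 10 gives (3R,4E)-3-[(2-methoxypropan-2-yl)peroxy]hex-4-enoic acid F11, and methylation as in step 11 gives methyl (3R,4E)-3-[(2-methoxypropan-2-yl)peroxy]hex-4-enoate F12. Perketal cleavage as in step 12 gives methyl (3R,4E)-3-hydroperoxyhex-4-enoate F13, and addition to 10 as in step 13 gives methyl (3R,4E)-3-{[(17E,19E)-3-methoxyhenicosa-1,17,19-trien-3-yl]peroxy}hex-4-enoate F14. Ring-closing metathesis of F14 with the second-generation Grubbs catalyst RuCl2(PCy3)(H2IMes)(=CHPh), propene being lost, gives the epimer pair 21, which goes on to step 15.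

Further compounds
F1 | step 13 | (17E,19E)-3,3-dimethoxyhenicosa-1,17,19-triene | C/C=C/C=C/CCCCCCCCCCCCCC(OC)(OC)C=C
F2 | step 14 | 14-{[tert-butyl(dimethyl)silyl]oxy}tetradecan-1-ol | CC(C)(C)[Si](C)(C)OCCCCCCCCCCCCCCO
F3 | step 14 | tert-butyl[(14-iodotetradecyl)oxy]dimethylsilane | CC(C)(C)[Si](C)(C)OCCCCCCCCCCCCCCI
F4 | step 14 | tert-butyl[(15-methoxyheptadeca-15,16-dien-1-yl)oxy]dimethylsilane | CC(C)(C)[Si](C)(C)OCCCCCCCCCCCCCCC(OC)=C=C
F5 | step 14 | methyl (3R)-3-[(17-{[tert-butyl(dimethyl)silyl]oxy}-3-methoxyheptadec-1-en-3-yl)peroxy]pent-4-enoate, both ketal epimers | CC(C)(C)[Si](C)(C)OCCCCCCCCCCCCCCC(OC)(C=C)OO[C@@H](C=C)CC(=O)OC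
F6 | step 14 | methyl 2-[(3R)-6-(14-{[tert-butyl(dimethyl)silyl]oxy}tetradecyl)-6-methoxy-3,6-dihydro-1,2-dioxin-3-yl]acetate, both C6 epimers | CC(C)(C)[Si](C)(C)OCCCCCCCCCCCCCCC1(OC)C=C[C@@H](CC(=O)OC)OO1
F7 | step 14 | methyl 2-[(3R)-6-(14-hydroxytetradecyl)-6-methoxy-3,6-dihydro-1,2-dioxin-3-yl]acetate, both C6 epimers | OCCCCCCCCCCCCCCC1(OC)C=C[C@@H](CC(=O)OC)OO1
F8 | step 14 | methyl 2-[(3R)-6-methoxy-6-(14-oxotetradecyl)-3,6-dihydro-1,2-dioxin-3-yl]acetate, both C6 epimers | O=CCCCCCCCCCCCCCC1(OC)C=C[C@@H](CC(=O)OC)OO1
F9 | step 14 | tributyl[(2E)-but-2-en-1-yl]phosphonium bromide | C/C=C/C[P+](CCCC)(CCCC)CCCC.[Br-]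
F10 | step 9 | (3R,4E)-3-[(2-methoxypropan-2-yl)peroxy]hex-4-enal | C/C=C/[C@@H](CC=O)OOC(C)(C)OC
F11 | step 9 | (3R,4E)-3-[(2-methoxypropan-2-yl)peroxy]hex-4-enoic acid | C/C=C/[C@@H](CC(=O)O)OOC(C)(C)OC
F12 | step 9 | methyl (3R,4E)-3-[(2-methoxypropan-2-yl)peroxy]hex-4-enoate | C/C=C/[C@@H](CC(=O)OC)OOC(C)(C)OC
F13 | step 9 | methyl (3R,4E)-3-hydroperoxyhex-4-enoate | C/C=C/[C@@H](CC(=O)OC)OO
F14 | step 9 | methyl (3R,4E)-3-{[(17E,19E)-3-methoxyhenicosa-1,17,19-trien-3-yl]peroxy}hex-4-enoate, both ketal epimers | C/C=C/C=C/CCCCCCCCCCCCCC(OC)(C=C)OO[C@@H](/C=C/C)CC(=O)OC
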